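**Plan**

1. Numbering used: decalin carbons C1–C10 (C4 = CMe2, C5=C6, C8 bears a methyl, C9 is quaternary, C10–H), C11 = benzylic CH2. Late cuts: hydroxyquinone ⇐ 2,3,5,6-tetramethoxyaryl; C8–CH3 ⇐ C8–acyl; the C5=C6/C10–H unit ⇐ an allylsilane (C6–SiMe3, C5=C10) by anti SE2' protonation.
2. Ring B is then cut at C6–C7 and C8–C9 as a [4+2] cycloaddition. C6, C5, C10 and C9 are contiguous and C5/C10 are shared with ring A, so after the double-bond shift they are an s-cis-locked 1,2-bis(alkylidene)cyclohexane diene whose termini are the two atoms that bond to the C7–C8 unit (an acrylate).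
3. The diene is cut at C5–C10 (ring A) and C9–C11: a 1,7-diyne is bicyclised on Cp2Zr and the inner Zr–C9 bond is benzylated with the complete aryl fragment.
4. Forward: nitrile alkylation builds the gem-dimethyl diyne; the Cp2Zr bicyclisation closes ring A and fixes both alkene geometries (SiMe3 outside on C6, benzyl inside on C9); the Diels–Alder reaction closes ring B; the quinone is unveiled last.
5. Stereochemistry: C8 from an (R)-4-benzyloxazolidinone auxiliary; C9 and C6 relative to C8 from the endo rule and the diene geometry; C10 from C6 by stereospecific anti protodesilylation, which also removes the helper silicon.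

Key step: step 9

**Route**

Step 1
Reactants: 1 isobutyronitrile; 2 6-chlorohex-2-yne
Product: 4 2,2-dimethyloct-6-ynenitrile, via lithiated isobutyronitrile 3 (not isolated)
Conditions: LiN(i-Pr)2 (1.1 equiv), THF, −78 °C; then 2, DMPU, −78 °C → rt
Reagents that add atoms: none
Why: Alkylation of a tertiary nitrile anion by a primary chloride is a standard route to a quaternary carbon, here the gem-dimethyl carbon C4.

Step 2
Reactants: 4 2,2-dimethyloct-6-ynenitrile
Product: 6 2,2-dimethyloct-6-ynal, via N-aluminated imine 5 (not isolated)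
Conditions: i-Bu2AlH (1.2 equiv), CH2Cl2, −78 °C; then 1 M HCl, 0 °C
Reagents that add atoms: water, O
Why: Reduction of a nitrile by i-Bu2AlH stops at the N-aluminated imine, which hydrolyses to the non-enolisable aldehyde, and the internal alkyne is inert at −78 °C.

Step 3
Reactants: 6 2,2-dimethyloct-6-ynal
Product: 7 3,3-dimethylnona-1,7-diyne
Conditions: dimethyl (1-diazo-2-oxopropyl)phosphonate (1.3 equiv), K2CO3 (2 equiv), MeOH, 0 °C → rt
Reagents that add atoms: dimethyl (1-diazo-2-oxopropyl)phosphonate, COP(=O)(OC)C(=[N+]=[N-])C(C)=O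
Why: The Seyferth–Gilbert homologation in its Ohira–Bestmann form turns an aldehyde into the terminal alkyne (the future C6) under mild base, and this aldehyde has no α-hydrogen to lose.

Step 4
Reactants: 7 3,3-dimethylnona-1,7-diyne
Product: 9 (3,3-dimethylnona-1,7-diyn-1-yl)trimethylsilane, via lithium acetylide 8 (not isolated)
Conditions: n-BuLi (1.05 equiv), THF, −78 °C; then Me3SiCl, −78 °C → rt
Reagents that add atoms: chlorotrimethylsilane, C[Si](C)(C)Cl
Why: Deprotonation and C-silylation of a terminal alkyne is routine and installs the helper silicon that later sits on C6.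

Step 5
Reactants: 10 1,2,4,5-tetramethoxybenzene
Product: 12 (2,3,5,6-tetramethoxyphenyl)methanol, via aryllithium 11 (not isolated)
Conditions: n-BuLi (1.1 equiv), THF, 0 °C → rt; then (CH2O)n, −78 °C → rt; aq. NH4Cl
Reagents that add atoms: formaldehyde (as paraformaldehyde), C=O
Why: The two ring C–H positions are equivalent and each is flanked by two methoxy groups, so directed lithiation is unambiguous and the aryllithium adds to formaldehyde.

Step 6
Reactants: 12 (2,3,5,6-tetramethoxyphenyl)methanol
Product: 13 3-(bromomethyl)-1,2,4,5-tetramethoxybenzene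
Conditions: PBr3 (0.4 equiv), Et2O, 0 °C; used at once
Reagents that add atoms: phosphorus tribromide, BrP(Br)Br
Why: PBr3 converts a primary benzylic alcohol into the bromide under routine conditions, and the electron-rich bromide is used crude to avoid solvolysis.

Step 7
Reactants: 9 (3,3-dimethylnona-1,7-diyn-1-yl)trimethylsilane; 13 3-(bromomethyl)-1,2,4,5-tetramethoxybenzene
Product: 16 [(E)-{(6Z)-2,2-dimethyl-6-[1-(2,3,5,6-tetramethoxyphenyl)propan-2-ylidene]cyclohexylidene}methyl]trimethylsilane, via zirconacyclopentadiene 14 (not isolated), via alkenylzirconium chloride 15 (not isolated)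
Conditions: Cp2ZrCl2 (1.1 equiv), n-BuLi (2.2 equiv), THF, −78 °C; then 9, −78 °C → rt; then CuCl (1.1 equiv), Pd(PPh3)4 (5 mol %), 13, 50 °C; then 1 M HCl, 0 °C
Reagents that add atoms: none
Why: Reductive bicyclisation of the 1,7-diyne on Cp2Zr closes ring A (C5–C10) with zirconium on the two inner positions, so transmetalation of the less hindered, non-silylated Zr–C9 bond to copper with benzylation, then protonolysis of the Zr–C6 bond, should give the diene with SiMe3 outside (E) and benzyl inside (Z) by retention at both alkenes.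

Step 8
Reactants: 17 (R)-4-benzyloxazolidin-2-one; 18 acryloyl chloride
Product: 20 (R)-3-acryloyl-4-benzyloxazolidin-2-one, via bromomagnesium amide 19 (not isolated)
Conditions: MeMgBr (1.0 equiv), THF, 0 °C; then 18, −78 °C → 0 °C
Reagents that add atoms: none
Why: N-Acylation of the oxazolidinone magnesium salt by the acid chloride is the standard entry to N-acryloyl oxazolidinones, and the low temperature limits polymerisation.

Step 9
Reactants: 16 [(E)-{(6Z)-2,2-dimethyl-6-[1-(2,3,5,6-tetramethoxyphenyl)propan-2-ylidene]cyclohexylidene}methyl]trimethylsilane; 20 (R)-3-acryloyl-4-benzyloxazolidin-2-one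
Product: 21 (4R)-4-benzyl-3-{[(1R,2S,4R)-1,5,5-trimethyl-1-[(2,3,5,6-tetramethoxyphenyl)methyl]-4-(trimethylsilyl)-1,2,3,4,5,6,7,8-octahydronaphthalen-2-yl]carbonyl}-1,3-oxazolidin-2-one
Conditions: 20 (1.0 equiv), Et2AlCl (1.5 equiv), CH2Cl2, −78 °C; then 16 (1.2 equiv), −78 → −40 °C; 1 M HCl, −78 °C
Reagents that add atoms: none
Why: Et2AlCl binds both imide carbonyls of 20 and locks the acryloyl group s-cis; the cycloaddition should be strongly asynchronous, with C6 of the diene (ipso to silicon) attacking the acrylimide β-carbon (C7) while positive charge builds at C5 (β to silicon) and at the fully substituted C9, which then bonds to C8. The closest known reactions are the Et2AlCl-promoted Diels–Alder reactions of N-acryloyloxazolidinones with acyclic and exocyclic dienes and the cycloadditions of 1-silyl-1,3-dienes that give allylsilanes. Ring B closes in the cycloaddition mode, suprafacial on both partners, the lagging C8–C9 bond being a 6-(enolexo)-endo-trig closure of the aluminium enolate onto the allyl cation. C8 (S) is set by the auxiliary, whose benzyl group covers one face of the chelate so that the diene adds to the Re face of the α-carbon; C9 (R) follows from the endo transition state and the Z geometry at C9=C10 (outer methyl cis, inner benzyl trans to the acyl group); C6 (R) follows from the E geometry at C5=C6 (outer silicon cis to the acyl group). The step needs regioselectivity (C7 to C6, C8 to C9), which the silyl group on C6 and the two alkyl groups on C9 secure by making C6 the nucleophilic terminus, and endo selectivity, which is favoured because the acyl group lies under C10, away from the gem-dimethyl group on C4.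

Step 10
Reactants: 21 Diels–Alder adduct (allylsilane)
Product: 22 (4R)-4-benzyl-3-{[(1S,2S,8aS)-1,5,5-trimethyl-1-[(2,3,5,6-tetramethoxyphenyl)methyl]-1,2,3,7,8,8a-hexahydronaphthalen-2-yl]carbonyl}-1,3-oxazolidin-2-one
Conditions: CF3CO2H (3 equiv), CH2Cl2, −20 → 0 °C; then H2O
Reagents that add atoms: none
Why: Protodesilylation of an allylsilane is an SE2' reaction in which the proton adds to C10 anti to the pseudoaxial C6–Si bond and loss of silicon from the β-silyl cation places the double bond at C5=C6, so C10 (S) is set from C6 and the helper group is removed.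

Step 11
Reactants: 22 desilylated imide
Product: 23 [(1S,2S,8aS)-1,5,5-trimethyl-1-[(2,3,5,6-tetramethoxyphenyl)methyl]-1,2,3,7,8,8a-hexahydronaphthalen-2-yl]methanol
Conditions: LiBH4 (2 equiv), H2O (1 equiv), Et2O, 0 °C → rt
Reagents that add atoms: none
Why: LiBH4 attacks the exocyclic imide carbonyl and reduces it to the primary alcohol with release of the auxiliary, after which C8 can no longer epimerise.

Step 12
Reactants: 23 primary alcohol
Product: 24 [(1S,2S,8aS)-1,5,5-trimethyl-1-[(2,3,5,6-tetramethoxyphenyl)methyl]-1,2,3,7,8,8a-hexahydronaphthalen-2-yl]methyl methanesulfonate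
Conditions: MsCl (1.5 equiv), Et3N (2 equiv), CH2Cl2, 0 °C
Reagents that add atoms: methanesulfonyl chloride, CS(=O)(=O)Cl
Why: Sulfonylation of a primary alcohol is routine and touches no stereocentre.

Step 13
Reactants: 24 mesylate
Product: 25 3-{[(1R,2S,8aS)-1,2,5,5-tetramethyl-1,2,3,7,8,8a-hexahydronaphthalen-1-yl]methyl}-1,2,4,5-tetramethoxybenzene
Conditions: LiEt3BH (4 equiv), THF, 0 → 65 °C
Reagents that add atoms: none
Why: LiEt3BH displaces primary, β-branched sulfonates by SN2 hydride transfer where weaker hydrides fail, which gives the methyl group on C8.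

Step 14
Reactants: 25 tetramethoxyarene
Product: 26 2,5-dimethoxy-3-{[(1R,2S,8aS)-1,2,5,5-tetramethyl-1,2,3,7,8,8a-hexahydronaphthalen-1-yl]methyl}cyclohexa-2,5-diene-1,4-dione
Conditions: (NH4)2Ce(NO3)6 (2.5 equiv), MeCN–H2O (2:1), 0 °C
Reagents that add atoms: water, O
Why: Oxidative demethylation of a 1,4-dimethoxyarene by tetravalent cerium gives the para-quinone, both para pairs of the symmetric aryl group lead to the same 2,5-dimethoxyquinone, and the hindered trisubstituted alkene should be left alone.

Step 15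
Reactants: 26 2,5-dimethoxyquinone
Product: 27 2-hydroxy-5-methoxy-3-{[(1R,2S,8aS)-1,2,5,5-tetramethyl-1,2,3,7,8,8a-hexahydronaphthalen-1-yl]methyl}cyclohexa-2,5-diene-1,4-dione (target)
Conditions: KOH (2 M aq.), MeOH, rt; then 1 M HCl
Reagents that add atoms: potassium hydroxide, [K+].[OH-]
Why: Hydroxide should add to the vinylogous ester next to the alkyl group, whose methoxy group is twisted out of conjugation by its two neighbours, and expel methoxide, and the resulting hydroxyquinone anion is inert to a second substitution, as in related 2-hydroxy-5-methoxy-3-alkylquinone endgames.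

**Compound list**

1 | isobutyronitrile | CC(C)C#N | starting material
2 | 6-chlorohex-2-yne | CC#CCCCCl | starting material
3 | lithiated isobutyronitrile (N-lithio ketenimine form) | CC(C)=C=N[Li] | intermediate
4 | 2,2-dimethyloct-6-ynenitrile | CC#CCCCC(C)(C)C#N | intermediate
5 | N-(diisobutylalumanyl)-2,2-dimethyloct-6-yn-1-imine | CC#CCCCC(C)(C)C=N[Al](CC(C)C)CC(C)C | intermediate
6 | 2,2-dimethyloct-6-ynal | CC#CCCCC(C)(C)C=O | intermediate
7 | 3,3-dimethylnona-1,7-diyne | CC#CCCCC(C)(C)C#C | intermediate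
8 | (3,3-dimethylnona-1,7-diyn-1-yl)lithium | CC#CCCCC(C)(C)C#C[Li] | intermediate
9 | (3,3-dimethylnona-1,7-diyn-1-yl)trimethylsilane | CC#CCCCC(C)(C)C#C[Si](C)(C)C | intermediate
10 | 1,2,4,5-tetramethoxybenzene | COc1cc(OC)c(OC)cc1OC | starting material
11 | (2,3,5,6-tetramethoxyphenyl)lithium | COc1cc(OC)c(OC)c([Li])c1OC | intermediate
12 | (2,3,5,6-tetramethoxyphenyl)methanol | COc1cc(OC)c(OC)c(CO)c1OC | intermediate
13 | 3-(bromomethyl)-1,2,4,5-tetramethoxybenzene | COc1cc(OC)c(OC)c(CBr)c1OC | intermediate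
14 | zirconacyclopentadiene from 9 (Cp2Zr bonded to C6 and C9, ring A closed; cyclopentadienyl groups drawn σ-bonded) | C[Si](C)(C)C1=C2C(=C(C)[Zr]1(C3C=CC=C3)C4C=CC=C4)CCCC2(C)C | intermediate
15 | chlorobis(cyclopentadienyl){(Z)-[(6Z)-2,2-dimethyl-6-[1-(2,3,5,6-tetramethoxyphenyl)propan-2-ylidene]cyclohexylidene](trimethylsilyl)methyl}zirconium | C[Si](C)(C)/C(=C1/C(=C(/C)Cc2c(OC)c(OC)cc(OC)c2OC)CCCC1(C)C)[Zr](Cl)(C3C=CC=C3)C4C=CC=C4 | intermediate
16 | [(E)-{(6Z)-2,2-dimethyl-6-[1-(2,3,5,6-tetramethoxyphenyl)propan-2-ylidene]cyclohexylidene}methyl]trimethylsilane | C[Si](C)(C)/C=C1/C(=C(/C)Cc2c(OC)c(OC)cc(OC)c2OC)CCCC1(C)C | intermediate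
17 | (R)-4-benzyloxazolidin-2-one | O=C1OC[C@@H](Cc2ccccc2)N1 | starting material
18 | acryloyl chloride | C=CC(=O)Cl | starting material
19 | bromomagnesium salt of (R)-4-benzyloxazolidin-2-one | O=C1OC[C@@H](Cc2ccccc2)N1[Mg]Br | intermediate
20 | (R)-3-acryloyl-4-benzyloxazolidin-2-one | C=CC(=O)N1[C@H](Cc2ccccc2)COC1=O | intermediate
21 | (4R)-4-benzyl-3-{[(1R,2S,4R)-1,5,5-trimethyl-1-[(2,3,5,6-tetramethoxyphenyl)methyl]-4-(trimethylsilyl)-1,2,3,4,5,6,7,8-octahydronaphthalen-2-yl]carbonyl}-1,3-oxazolidin-2-one | COc1cc(OC)c(OC)c(C[C@@]2(C)C3=C(C(C)(C)CCC3)[C@H]([Si](C)(C)C)C[C@@H]2C(=O)N4[C@H](Cc5ccccc5)COC4=O)c1OC | intermediate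
22 | (4R)-4-benzyl-3-{[(1S,2S,8aS)-1,5,5-trimethyl-1-[(2,3,5,6-tetramethoxyphenyl)methyl]-1,2,3,7,8,8a-hexahydronaphthalen-2-yl]carbonyl}-1,3-oxazolidin-2-one | COc1cc(OC)c(OC)c(C[C@@]2(C)[C@@H]3CCCC(C)(C)C3=CC[C@@H]2C(=O)N4[C@H](Cc5ccccc5)COC4=O)c1OC | intermediate
23 | [(1S,2S,8aS)-1,5,5-trimethyl-1-[(2,3,5,6-tetramethoxyphenyl)methyl]-1,2,3,7,8,8a-hexahydronaphthalen-2-yl]methanol | COc1cc(OC)c(OC)c(C[C@@]2(C)[C@@H]3CCCC(C)(C)C3=CC[C@@H]2CO)c1OC | intermediate
24 | [(1S,2S,8aS)-1,5,5-trimethyl-1-[(2,3,5,6-tetramethoxyphenyl)methyl]-1,2,3,7,8,8a-hexahydronaphthalen-2-yl]methyl methanesulfonate | COc1cc(OC)c(OC)c(C[C@@]2(C)[C@@H]3CCCC(C)(C)C3=CC[C@@H]2COS(C)(=O)=O)c1OC | intermediate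
25 | 3-{[(1R,2S,8aS)-1,2,5,5-tetramethyl-1,2,3,7,8,8a-hexahydronaphthalen-1-yl]methyl}-1,2,4,5-tetramethoxybenzene | COc1cc(OC)c(OC)c(C[C@@]2(C)[C@@H]3CCCC(C)(C)C3=CC[C@@H]2C)c1OC | intermediate
26 | 2,5-dimethoxy-3-{[(1R,2S,8aS)-1,2,5,5-tetramethyl-1,2,3,7,8,8a-hexahydronaphthalen-1-yl]methyl}cyclohexa-2,5-diene-1,4-dione | COC1=CC(=O)C(OC)=C(C[C@@]2(C)[C@@H]3CCCC(C)(C)C3=CC[C@@H]2C)C1=O | intermediate
27 | 2-hydroxy-5-methoxy-3-{[(1R,2S,8aS)-1,2,5,5-tetramethyl-1,2,3,7,8,8a-hexahydronaphthalen-1-yl]methyl}cyclohexa-2,5-diene-1,4-dione | COC1=CC(=O)C(O)=C(C[C@@]2(C)[C@@H]3CCCC(C)(C)C3=CC[C@@H]2C)C1=O | target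

**Step count and risks**

Total step count: 15. Longest linear sequence: 12 steps (steps 1–4, 7, 9–15).

The three steps most likely to fail:

Step 9 (key cycloaddition). The twisted, fully substituted diene terminus may react too slowly, the silyl-stabilised zwitterion may lose silicon before ring closure (ipso substitution without annulation), or endo and facial selectivity may erode at the temperature the diene needs. The fallback replaces auxiliary control under a strong aluminium Lewis acid by catalyst control under a milder one. It sets out from 16, which is combined with commercial 3-acryloyloxazolidin-2-one and 10 mol % of the Cu(SbF6)2 complex of (S,S)-2,2'-(propane-2,2-diyl)bis(4-tert-butyl-4,5-dihydro-1,3-oxazole) (a divalent copper catalyst) in CH2Cl2 at rt. This should give 3-{[(1R,2S,4R)-1,5,5-trimethyl-1-[(2,3,5,6-tetramethoxyphenyl)methyl]-4-(trimethylsilyl)-1,2,3,4,5,6,7,8-octahydronaphthalen-2-yl]carbonyl}-1,3-oxazolidin-2-one F3. Protodesilylation as in step 10 would give 3-{[(1S,2S,8aS)-1,5,5-trimethyl-1-[(2,3,5,6-tetramethoxyphenyl)methyl]-1,2,3,7,8,8a-hexahydronaphthalen-2-yl]carbonyl}-1,3-oxazolidin-2-one F4, and LiBH4 reduction brings the fallback back to the route at 23.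

Step 7 (diene assembly). Transmetalation of the two Zr–C bonds may be incomplete or unselective, alkylation of the hindered alkenylcopper may be slow, the benzylic bromide may homocouple in a Wurtz-type reaction, and the zirconacycle may form sluggishly because SiMe3 and the CMe2 carbon end up cis on C5=C6. The fallback reverses the polarity of the coupling. It sets out from 9: zirconacycle 14 is formed as before and cleaved at the non-silylated Zr–C9 bond with I2 (1.0 equiv, THF, −78 → 0 °C; then 1 M HCl) to give [(E)-{(6Z)-6-(1-iodoethylidene)-2,2-dimethylcyclohexylidene}methyl]trimethylsilane F1. Bromide 13 is converted with zinc dust and LiCl in THF into (2,3,5,6-tetramethoxybenzyl)zinc bromide F2. A Negishi coupling of F1 with F2 (Pd(PPh3)4, THF, 50 °C) proceeds with retention at the alkene and comes back to the route at 16.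

Step 15 (regioselective hydrolysis). Hydroxide may attack the unhindered vinylogous ester next to the ring C–H instead of the one next to the alkyl group, or both may be hydrolysed. The fallback sets the regiochemistry by methylation instead of hydrolysis. It sets out from 26, which is hydrolysed at both positions (aq. NaOH, EtOH, 60 °C; then 1 M HCl) to 2,5-dihydroxy-3-{[(1R,2S,8aS)-1,2,5,5-tetramethyl-1,2,3,7,8,8a-hexahydronaphthalen-1-yl]methyl}cyclohexa-2,5-diene-1,4-dione F5. Acid-catalysed mono-O-methylation (MeOH, cat. H2SO4, rt) should then take place at the unhindered hydroxyl remote from the alkyl group, as in related 2,5-dihydroxy-3-alkylquinones, and comes back to the route at 27.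

Further compounds
F1 | step 7 | [(E)-{(6Z)-6-(1-iodoethylidene)-2,2-dimethylcyclohexylidene}methyl]trimethylsilane | C[Si](C)(C)/C=C1/C(=C(/C)I)CCCC1(C)C
F2 | step 7 | (2,3,5,6-tetramethoxybenzyl)zinc bromide | COc1cc(OC)c(OC)c(C[Zn]Br)c1OC
F3 | step 9 | 3-{[(1R,2S,4R)-1,5,5-trimethyl-1-[(2,3,5,6-tetramethoxyphenyl)methyl]-4-(trimethylsilyl)-1,2,3,4,5,6,7,8-octahydronaphthalen-2-yl]carbonyl}-1,3-oxazolidin-2-one | COc1cc(OC)c(OC)c(C[C@@]2(C)C3=C(C(C)(C)CCC3)[C@H]([Si](C)(C)C)C[C@@H]2C(=O)N4CCOC4=O)c1OC
F4 | step 9 | 3-{[(1S,2S,8aS)-1,5,5-trimethyl-1-[(2,3,5,6-tetramethoxyphenyl)methyl]-1,2,3,7,8,8a-hexahydronaphthalen-2-yl]carbonyl}-1,3-oxazolidin-2-one | COc1cc(OC)c(OC)c(C[C@@]2(C)[C@@H]3CCCC(C)(C)C3=CC[C@@H]2C(=O)N4CCOC4=O)c1OC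
F5 | step 15 | 2,5-dihydroxy-3-{[(1R,2S,8aS)-1,2,5,5-tetramethyl-1,2,3,7,8,8a-hexahydronaphthalen-1-yl]methyl}cyclohexa-2,5-diene-1,4-dione | OC1=CC(=O)C(O)=C(C[C@@]2(C)[C@@H]3CCCC(C)(C)C3=CC[C@@H]2C)C1=O
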